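Everything rests on cutting the C5–O1 bond of the tetrahydrofuran (O1, C2 bearing ring A, C3, C4, C5 bearing ring B). C5 lies at the benzylic position para to the ring B phenol oxygen and holds its aryl group trans to the C4 methyl, so it can travel as a methylene and be oxidised at the end. DDQ converts the ring B 4-hydroxybenzyl unit of open-chain alcohol 12 into a para-quinone methide, which the C2 hydroxyl captures: ring, C5–O1 bond and C5 stereocentre arise in one operation. Precursor 12 has ring A as benzyl ether, ring B as the only free phenol, and C2, C3 and C4 already set.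

Key step: step 9

Assumption: in step 3 the (S)-configured t-Bu-PHOX ligand is taken to open the meso anhydride towards the (2R,3S) keto acid 7; the sense of induction depends on the ligand alone, so its mirror image would be used if the opposite enantiomer formed.

Step 1
Reactants: 1 2,3-dimethylmaleic anhydride
Product: 2 meso-2,3-dimethylsuccinic anhydride [(3R,4S)-3,4-dimethyloxolane-2,5-dione, methyls cis]
Conditions: H2 (3 atm), 10% Pd/C, EtOAc, rt
Reagents that add atoms: none
Why: Heterogeneous catalytic hydrogenation delivers both hydrogens to one face of the tetrasubstituted alkene, so the cis (meso) anhydride carrying the later C3/C4 cis-dimethyl pattern should result.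

Step 2
Reactants: 3 4-bromo-2-methoxyphenol
Product: 4 1-(benzyloxy)-4-bromo-2-methoxybenzene
Conditions: BnBr, K2CO3, DMF, rt
Reagents that add atoms: benzyl bromide, BrCc1ccccc1
Why: Williamson etherification of the phenoxide gives the single aryl bromide that serves as the source of rings A, B and C.

Step 3
Reactants: 4 1-(benzyloxy)-4-bromo-2-methoxybenzene; 2 meso-2,3-dimethylsuccinic anhydride
Product: 7 (2R,3S)-4-[4-(benzyloxy)-3-methoxyphenyl]-2,3-dimethyl-4-oxobutanoic acid, via aryllithium 5 (not isolated), via arylzinc triflate 6 (not isolated)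
Conditions: n-BuLi, THF, −78 °C; Zn(OTf)2, −78 °C to rt; then 2, [Rh(cod)Cl]2 (4 mol %), (S)-t-Bu-PHOX (8 mol %), THF, 50 °C; aq. HCl
Reagents that add atoms: none
Why: Rhodium-catalysed enantioselective desymmetrisation of a cyclic meso anhydride by an arylzinc reagent acylates ring B at one of the two enantiotopic carbonyl groups, so the chiral ligand fixes both methyl-bearing centres (later C3 and C4) in absolute terms while their cis relationship is untouched.

Step 4
Reactants: 7 (2R,3S)-4-[4-(benzyloxy)-3-methoxyphenyl]-2,3-dimethyl-4-oxobutanoic acid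
Product: 8 (2R,3R)-4-(4-hydroxy-3-methoxyphenyl)-2,3-dimethylbutanoic acid
Conditions: H2 (3 atm), 10% Pd/C, AcOH, 40 °C
Reagents that add atoms: none
Why: Catalytic hydrogenolysis removes the benzyl ether and takes the electron-rich aryl ketone through its benzylic alcohol (or lactone) to the methylene, as is usual for 4-aryl-4-oxobutanoic acids, without touching the two stereocentres.

Step 5
Reactants: 8 (2R,3R)-4-(4-hydroxy-3-methoxyphenyl)-2,3-dimethylbutanoic acid
Product: 9 (2R,3R)-4-(4-hydroxy-3-methoxyphenyl)-N-methoxy-N,2,3-trimethylbutanamide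
Conditions: MeNH(OMe)·HCl, EDC·HCl, HOBt, N-methylmorpholine, CH2Cl2, 0 °C to rt
Reagents that add atoms: N,O-dimethylhydroxylamine hydrochloride, CNOC.Cl
Why: Carbodiimide/HOBt amide coupling acylates the amine much faster than the phenol, so the Weinreb amide should form without phenol protection and without risk to the α-stereocentre.

Step 6
Reactants: 9 (2R,3R)-4-(4-hydroxy-3-methoxyphenyl)-N-methoxy-N,2,3-trimethylbutanamide
Product: 10 (2R,3R)-4-(4-hydroxy-3-methoxyphenyl)-2,3-dimethylbutanal
Conditions: LiAlH4 (2.5 equiv), THF, −78 to 0 °C; then cold aq. KHSO4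
Reagents that add atoms: none
Why: Weinreb amide reduction stops at the chelated tetrahedral aluminate, which releases the aldehyde only on quenching, one hydride equivalent being spent on the phenol and the crude aldehyde being used at once to avoid α-epimerisation.

Step 7
Reactants: 4 1-(benzyloxy)-4-bromo-2-methoxybenzene
Product: 11 [4-(benzyloxy)-3-methoxyphenyl]magnesium bromide, kept as a titrated THF stock solution under argon
Conditions: Mg turnings, cat. I2, THF, rt to 40 °C
Reagents that add atoms: magnesium, [Mg]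
Why: Grignard formation by insertion of magnesium into the aryl C–Br bond is routine for this electron-rich aryl bromide, and one batch of the titrated solution supplies both later aryl additions (steps 8 and 11).

Step 8
Reactants: 10 (2R,3R)-4-(4-hydroxy-3-methoxyphenyl)-2,3-dimethylbutanal; 11 [4-(benzyloxy)-3-methoxyphenyl]magnesium bromide
Product: 12 (1S,2R,3R)-1-[4-(benzyloxy)-3-methoxyphenyl]-4-(4-hydroxy-3-methoxyphenyl)-2,3-dimethylbutan-1-ol
Conditions: 10 added to 11 (3 equiv), THF, −78 °C; aq. NH4Cl
Reagents that add atoms: none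
Why: Grignard addition to the α-methyl aldehyde under Felkin–Anh control (branched C3 substituent anti to the incoming aryl, attack past the α-hydrogen) should give the 1,2-syn alcohol with the new carbinol centre S, the first equivalent of 11 merely deprotonating the phenol.

Step 9
Reactants: 12 (1S,2R,3R)-1-[4-(benzyloxy)-3-methoxyphenyl]-4-(4-hydroxy-3-methoxyphenyl)-2,3-dimethylbutan-1-ol
Product: 14 (2S,3R,4S,5S)-2-[4-(benzyloxy)-3-methoxyphenyl]-5-(4-hydroxy-3-methoxyphenyl)-3,4-dimethyltetrahydrofuran, via quinone methide 13 (not isolated)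
Conditions: DDQ (1.05 equiv), CH2Cl2, 0 °C; aq. NaHCO3
Reagents that add atoms: none
Why: DDQ forms a charge-transfer complex with the electron-rich ring B phenol and removes hydride from its para benzylic CH2 (C5) to give para-quinone methide 13, and the C2 hydroxyl then adds to the exocyclic methide carbon in an oxa-1,6-conjugate addition that restores the aromatic ring. The closest known reaction type is the DDQ oxidation of 4-alkylphenols to quinone methides with intramolecular capture by a hydroxyl group, which has been applied to aryltetrahydrofuran lignans. The tetrahydrofuran closes in the 5-exo-trig mode, O1 attacking C5 while the methide double bond stays outside the new ring. The new C5 stereocentre is controlled by the neighbouring C4 methyl, because the oxygen approaches the planar methide so that the aryl group ends up trans to that methyl, whereas the alternative would crowd all four ring substituents onto one face. The step needs chemoselectivity for ring B over the ring A benzylic carbinol and retention at C2, and both are secured because only ring B carries a free phenol (the ring A benzyl ether cannot form a quinone methide) and one equivalent of DDQ at 0 °C leaves no oxidant for the slower oxidation of the C2 carbinol or of the product. C2, C3 and C4 are carried over unchanged from 12.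

Step 10
Reactants: 15 ethyl (S)-lactate
Product: 16 (S)-2-hydroxy-N-methoxy-N-methylpropanamide
Conditions: MeNH(OMe)·HCl, i-PrMgCl, THF, −20 to 0 °C; aq. NH4Cl
Reagents that add atoms: N,O-dimethylhydroxylamine hydrochloride, CNOC.Cl
Why: Aminolysis of the ester by the chloromagnesium amide of N,O-dimethylhydroxylamine gives the Weinreb amide, the α-stereocentre being protected from enolisation as its magnesium alkoxide.

Step 11
Reactants: 16 (S)-2-hydroxy-N-methoxy-N-methylpropanamide; 11 [4-(benzyloxy)-3-methoxyphenyl]magnesium bromide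
Product: 17 (S)-1-[4-(benzyloxy)-3-methoxyphenyl]-2-hydroxypropan-1-one
Conditions: 11 (2.5 equiv), THF, 0 °C to rt; aq. NH4Cl
Reagents that add atoms: none
Why: In this Weinreb ketone synthesis the Grignard reagent adds once to the amide (one equivalent being consumed by the free hydroxyl) and the chelated adduct collapses to the ketone only on work-up, so the lactate stereocentre is retained.

Step 12
Reactants: 17 (S)-1-[4-(benzyloxy)-3-methoxyphenyl]-2-hydroxypropan-1-one
Product: 18 (S)-1-[4-(benzyloxy)-3-methoxyphenyl]-1-oxopropan-2-yl 4-methylbenzenesulfonate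
Conditions: TsCl, pyridine, CH2Cl2, 0 °C to rt
Reagents that add atoms: 4-toluenesulfonyl chloride, Cc1ccc(cc1)S(Cl)(=O)=O
Why: O-Sulfonylation of the secondary alcohol leaves its C–O bond intact, so the (S) configuration is kept and a leaving group activated by the adjacent carbonyl is installed.

Step 13
Reactants: 14 (2S,3R,4S,5S)-2-[4-(benzyloxy)-3-methoxyphenyl]-5-(4-hydroxy-3-methoxyphenyl)-3,4-dimethyltetrahydrofuran; 18 (S)-1-[4-(benzyloxy)-3-methoxyphenyl]-1-oxopropan-2-yl 4-methylbenzenesulfonate
Product: 19 (R)-1-[4-(benzyloxy)-3-methoxyphenyl]-2-{4-[(2S,3S,4R,5S)-5-(4-benzyloxy-3-methoxyphenyl)-3,4-dimethyltetrahydrofuran-2-yl]-2-methoxyphenoxy}propan-1-one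
Conditions: K2CO3, DMF, 0 °C to rt
Reagents that add atoms: none
Why: Williamson-type SN2 displacement of the carbonyl-activated secondary tosylate by the ring B phenoxide proceeds with inversion, turning the (S) tosylate into the (R) aryl ether, while the mild carbonate base limits enolisation of the product.

Step 14
Reactants: 19 (R)-1-[4-(benzyloxy)-3-methoxyphenyl]-2-{4-[(2S,3S,4R,5S)-5-(4-benzyloxy-3-methoxyphenyl)-3,4-dimethyltetrahydrofuran-2-yl]-2-methoxyphenoxy}propan-1-one
Product: 20 (1S,2R)-1-[4-(benzyloxy)-3-methoxyphenyl]-2-{4-[(2S,3S,4R,5S)-5-(4-benzyloxy-3-methoxyphenyl)-3,4-dimethyltetrahydrofuran-2-yl]-2-methoxyphenoxy}propan-1-ol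
Conditions: Zn(BH4)2, Et2O–CH2Cl2, −20 °C; aq. NH4Cl
Reagents that add atoms: none
Why: In this chelation-controlled (Cram chelate) hydride reduction zinc bridges the carbonyl and the α-aryloxy oxygen and hydride enters from the side of the α-hydrogen, which should give the erythro (1S,2R) alcohol.

Step 15
Reactants: 20 (1S,2R)-1-[4-(benzyloxy)-3-methoxyphenyl]-2-{4-[(2S,3S,4R,5S)-5-(4-benzyloxy-3-methoxyphenyl)-3,4-dimethyltetrahydrofuran-2-yl]-2-methoxyphenoxy}propan-1-ol
Product: 21 (1S,2R)-1-(4-hydroxy-3-methoxyphenyl)-2-{4-[(2S,3S,4R,5S)-5-(4-hydroxy-3-methoxyphenyl)-3,4-dimethyltetrahydrofuran-2-yl]-2-methoxyphenoxy}propan-1-ol (CNP0171079.3)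
Conditions: H2 (1 atm), 10% Pd/C, EtOAc, rt
Reagents that add atoms: none
Why: Catalytic hydrogenolysis of the two aryl benzyl ethers under neutral conditions is much faster than cleavage of the tetrahydrofuran benzylic C–O bonds or of the benzylic alcohol, so both phenols should be freed without touching any stereocentre.

Compound list
1 | 2,3-dimethylmaleic anhydride | CC1=C(C)C(=O)OC1=O | starting material
2 | meso-2,3-dimethylsuccinic anhydride, (3R,4S)-3,4-dimethyloxolane-2,5-dione | C[C@@H]1[C@H](C)C(=O)OC1=O | intermediate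
3 | 4-bromo-2-methoxyphenol | COc1cc(Br)ccc1O | starting material
4 | 1-(benzyloxy)-4-bromo-2-methoxybenzene | COc1cc(Br)ccc1OCc1ccccc1 | intermediate
5 | [4-(benzyloxy)-3-methoxyphenyl]lithium (formed in the flask) | COc1cc([Li])ccc1OCc1ccccc1 | intermediate
6 | [4-(benzyloxy)-3-methoxyphenyl]zinc trifluoromethanesulfonate (formed in the flask) | COc1cc([Zn]OS(=O)(=O)C(F)(F)F)ccc1OCc1ccccc1 | intermediate
7 | (2R,3S)-4-[4-(benzyloxy)-3-methoxyphenyl]-2,3-dimethyl-4-oxobutanoic acid | OC(=O)[C@H](C)[C@H](C)C(=O)c1ccc(OCc2ccccc2)c(OC)c1 | intermediate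
8 | (2R,3R)-4-(4-hydroxy-3-methoxyphenyl)-2,3-dimethylbutanoic acid | OC(=O)[C@H](C)[C@H](C)Cc1ccc(O)c(OC)c1 | intermediate
9 | (2R,3R)-4-(4-hydroxy-3-methoxyphenyl)-N-methoxy-N,2,3-trimethylbutanamide | CON(C)C(=O)[C@H](C)[C@H](C)Cc1ccc(O)c(OC)c1 | intermediate
10 | (2R,3R)-4-(4-hydroxy-3-methoxyphenyl)-2,3-dimethylbutanal | O=C[C@H](C)[C@H](C)Cc1ccc(O)c(OC)c1 | intermediate
11 | [4-(benzyloxy)-3-methoxyphenyl]magnesium bromide (titrated THF stock solution) | COc1cc([Mg]Br)ccc1OCc1ccccc1 | intermediate
12 | (1S,2R,3R)-1-[4-(benzyloxy)-3-methoxyphenyl]-4-(4-hydroxy-3-methoxyphenyl)-2,3-dimethylbutan-1-ol | COc1cc([C@@H](O)[C@H](C)[C@H](C)Cc2ccc(O)c(OC)c2)ccc1OCc1ccccc1 | intermediate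
13 | 4-{(2R,3R,4S)-4-[4-(benzyloxy)-3-methoxyphenyl]-4-hydroxy-2,3-dimethylbutylidene}-2-methoxycyclohexa-2,5-dien-1-one, the ring B para-quinone methide (formed in the flask, alkene geometry not defined) | COc1cc([C@@H](O)[C@H](C)[C@H](C)C=C2C=CC(=O)C(OC)=C2)ccc1OCc1ccccc1 | intermediate
14 | (2S,3R,4S,5S)-2-[4-(benzyloxy)-3-methoxyphenyl]-5-(4-hydroxy-3-methoxyphenyl)-3,4-dimethyltetrahydrofuran | COc1cc([C@H]2O[C@H](c3ccc(O)c(OC)c3)[C@@H](C)[C@H]2C)ccc1OCc1ccccc1 | intermediate
15 | ethyl (S)-lactate | C[C@H](O)C(=O)OCC | starting material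
16 | (S)-2-hydroxy-N-methoxy-N-methylpropanamide | C[C@H](O)C(=O)N(C)OC | intermediate
17 | (S)-1-[4-(benzyloxy)-3-methoxyphenyl]-2-hydroxypropan-1-one | C[C@H](O)C(=O)c1ccc(OCc2ccccc2)c(OC)c1 | intermediate
18 | (S)-1-[4-(benzyloxy)-3-methoxyphenyl]-1-oxopropan-2-yl 4-methylbenzenesulfonate | C[C@H](OS(=O)(=O)c1ccc(C)cc1)C(=O)c1ccc(OCc2ccccc2)c(OC)c1 | intermediate
19 | (R)-1-[4-(benzyloxy)-3-methoxyphenyl]-2-{4-[(2S,3S,4R,5S)-5-(4-benzyloxy-3-methoxyphenyl)-3,4-dimethyltetrahydrofuran-2-yl]-2-methoxyphenoxy}propan-1-one | COc1cc([C@H]2O[C@H](c3ccc(O[C@H](C)C(=O)c4ccc(OCc5ccccc5)c(OC)c4)c(OC)c3)[C@@H](C)[C@H]2C)ccc1OCc1ccccc1 | intermediate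
20 | (1S,2R)-1-[4-(benzyloxy)-3-methoxyphenyl]-2-{4-[(2S,3S,4R,5S)-5-(4-benzyloxy-3-methoxyphenyl)-3,4-dimethyltetrahydrofuran-2-yl]-2-methoxyphenoxy}propan-1-ol | COc1cc([C@H]2O[C@H](c3ccc(O[C@H](C)[C@@H](O)c4ccc(OCc5ccccc5)c(OC)c4)c(OC)c3)[C@@H](C)[C@H]2C)ccc1OCc1ccccc1 | intermediate
21 | (1S,2R)-1-(4-hydroxy-3-methoxyphenyl)-2-{4-[(2S,3S,4R,5S)-5-(4-hydroxy-3-methoxyphenyl)-3,4-dimethyltetrahydrofuran-2-yl]-2-methoxyphenoxy}propan-1-ol | COc1cc([C@H]2O[C@H](c3ccc(O[C@H](C)[C@@H](O)c4ccc(O)c(OC)c4)c(OC)c3)[C@@H](C)[C@H]2C)ccc1O | target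

Total step count: 15. Longest linear sequence: 10 steps (steps 2, 3, 4, 5, 6, 8, 9, 13, 14 and 15, from 3 to 21).

Steps most likely to fail

Step 9. The risks are over-oxidation (of the C2 carbinol, or a second oxidation of the product at C5), tautomerisation of the quinone methide to a styrene before ring closure, and incomplete facial selectivity at C5. The fallback forms the ring from a C5-oxygenated lactone and sets C2 last by hydride delivery; it sets out from 2 and 3 and comes back at 14. Bromophenol 3 would be silylated (i-Pr3SiCl, imidazole, DMF) to (4-bromo-2-methoxyphenoxy)tri(propan-2-yl)silane F1. F1 would be taken through the protocol of step 3 (via the aryllithium F2 and the arylzinc triflate F3) with anhydride 2 to the silyl-protected keto acid F4. Felkin-selective reduction with LiBH(s-Bu)3 (excess, THF, −78 °C) should give the hydroxy acid F5, which closes on acidic work-up to the 4,5-trans lactone F6. Addition of Grignard reagent 11 from the stock solution of step 7 (1.2 equiv, THF, −78 to 0 °C) to the lactone would give the hemiketal F7. Et3SiH/BF3·OEt2 at −78 °C would reduce the derived oxocarbenium ion with hydride entering anti to the C3 methyl, which should give the 2,3-cis tetrahydrofuran silyl ether F8. Bu4NF in THF would then free the ring B phenol to give 14.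

Step 8. The risks are poor facial selectivity in the aryl addition and α-epimerisation of aldehyde 10 before it reacts. The fallback replaces substrate control by reagent control; it sets out from 9 and comes back at 12. Weinreb amide 9 would be treated with 11 (3 equiv, THF, 0 °C) to give the aryl ketone (2R,3R)-1-[4-(benzyloxy)-3-methoxyphenyl]-4-(4-hydroxy-3-methoxyphenyl)-2,3-dimethylbutan-1-one F9. Corey–Bakshi–Shibata reduction with the (R)-configured 2-methyl-oxazaborolidine and BH3·SMe2 (excess, to allow for the phenol) should then give the (1S) alcohol 12, by analogy with other aryl alkyl ketones.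

Step 14. The risks are weak chelation by the aryl ether oxygen, which would let non-chelated attack erode the erythro selectivity, and partial epimerisation at the carbon next to the carbonyl. The fallback hands stereocontrol to a catalyst: Noyori-type asymmetric transfer hydrogenation of 19 with RuCl[(R,R)-TsDPEN](p-cymene) in HCO2H/Et3N at rt, in which the ligand and not the neighbouring stereocentre sets the carbinol configuration. It sets out from 19 and comes back at 20 without any new compound.

Further compounds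
F1 | step 9 | (4-bromo-2-methoxyphenoxy)tri(propan-2-yl)silane | COc1cc(Br)ccc1O[Si](C(C)C)(C(C)C)C(C)C
F2 | step 9 | {3-methoxy-4-[tri(propan-2-yl)silyloxy]phenyl}lithium | COc1cc([Li])ccc1O[Si](C(C)C)(C(C)C)C(C)C
F3 | step 9 | {3-methoxy-4-[tri(propan-2-yl)silyloxy]phenyl}zinc trifluoromethanesulfonate | COc1cc([Zn]OS(=O)(=O)C(F)(F)F)ccc1O[Si](C(C)C)(C(C)C)C(C)C
F4 | step 9 | (2R,3S)-4-{3-methoxy-4-[tri(propan-2-yl)silyloxy]phenyl}-2,3-dimethyl-4-oxobutanoic acid | OC(=O)[C@H](C)[C@H](C)C(=O)c1ccc(O[Si](C(C)C)(C(C)C)C(C)C)c(OC)c1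
F5 | step 9 | (2R,3S,4S)-4-hydroxy-4-{3-methoxy-4-[tri(propan-2-yl)silyloxy]phenyl}-2,3-dimethylbutanoic acid | OC(=O)[C@H](C)[C@H](C)[C@H](O)c1ccc(O[Si](C(C)C)(C(C)C)C(C)C)c(OC)c1
F6 | step 9 | (3R,4S,5S)-5-{3-methoxy-4-[tri(propan-2-yl)silyloxy]phenyl}-3,4-dimethyloxolan-2-one | O=C1O[C@H](c2ccc(O[Si](C(C)C)(C(C)C)C(C)C)c(OC)c2)[C@@H](C)[C@H]1C
F7 | step 9 | (3R,4S,5S)-2-[4-(benzyloxy)-3-methoxyphenyl]-5-{3-methoxy-4-[tri(propan-2-yl)silyloxy]phenyl}-3,4-dimethyloxolan-2-ol (either anomer) | COc1cc(C2(O)O[C@H](c3ccc(O[Si](C(C)C)(C(C)C)C(C)C)c(OC)c3)[C@@H](C)[C@H]2C)ccc1OCc1ccccc1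
F8 | step 9 | (2S,3R,4S,5S)-2-[4-(benzyloxy)-3-methoxyphenyl]-5-{3-methoxy-4-[tri(propan-2-yl)silyloxy]phenyl}-3,4-dimethyloxolane | COc1cc([C@H]2O[C@H](c3ccc(O[Si](C(C)C)(C(C)C)C(C)C)c(OC)c3)[C@@H](C)[C@H]2C)ccc1OCc1ccccc1
F9 | step 8 | (2R,3R)-1-[4-(benzyloxy)-3-methoxyphenyl]-4-(4-hydroxy-3-methoxyphenyl)-2,3-dimethylbutan-1-one | COc1cc(C(=O)[C@H](C)[C@H](C)Cc2ccc(O)c(OC)c2)ccc1OCc1ccccc1
F0 | step 14 | none | none
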